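The cycloheptane ring hides a cyclohepta-1,4-diene retron: the isoprene-shaped segment C7–C8(Me)–C9–C10 is joined at its ends to C6 and to the quaternary C1 of the cyclopentane (daucane numbering: C1 methyl-bearing fusion carbon, C4 isopropyl carbinol, C5 fusion CH, C6 ester carbon). In one operation a rhodium vinylcarbene at C6, released from the sulfonylhydrazone of an enantiopure 5-silyloxy-2-methylcyclopentene-1-carbaldehyde, cyclopropanates isoprene (C6–C7) and the cis-divinylcyclopropane undergoes Cope rearrangement (C1–C10), closing the seven-membered ring and delivering C10 to C1 anti to the C4 silyloxy group. Hydroboration of C5=C6, epoxide hydrolysis at C8/C9 and isopropyl addition to a C4 ketone finish the functionality.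

Key step: step 5

Remark: daucane numbering is used in the Why lines (C1 quaternary C–Me, C2, C3, C4, C5 fusion CH, C6, C7, C8 C–Me, C9, C10); β is the face of the C1 methyl.
Remark: 2-(trifluoromethyl)benzenesulfonohydrazide 5 is taken as a purchasable reagent (otherwise it is one step from the sulfonyl chloride and hydrazine hydrate).

Step 1
Reactants: 1 2-bromo-3-methylcyclopent-2-en-1-one
Product: 2 (S)-2-bromo-3-methylcyclopent-2-en-1-ol
Conditions: (R)-2-methyl-CBS-oxazaborolidine (10 mol %), BH3·SMe2, THF, −20 °C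
Reagents that add atoms: none
Why: Corey–Bakshi–Shibata reduction, in which the bromovinyl arm acts as the large substituent, so the (R)-oxazaborolidine should deliver hydride to the face that gives the (S)-allylic alcohol, as is usual for 2-halocycloalkenones.

Step 2
Reactants: 2 (S)-2-bromo-3-methylcyclopent-2-en-1-ol
Product: 3 (S)-[(2-bromo-3-methylcyclopent-2-en-1-yl)oxy](tert-butyl)dimethylsilane
Conditions: TBSCl, imidazole, DMF, rt
Reagents that add atoms: tert-butyldimethylsilyl chloride, CC(C)(C)[Si](C)(C)Cl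
Why: Standard imidazole-promoted silylation of a secondary alcohol, which does not touch the stereocentre and installs the bulky group that later shields the β face.

Step 3
Reactants: 3 (S)-[(2-bromo-3-methylcyclopent-2-en-1-yl)oxy](tert-butyl)dimethylsilane
Product: 4 (S)-5-[(tert-butyldimethylsilyl)oxy]-2-methylcyclopent-1-ene-1-carbaldehyde
Conditions: t-BuLi (2.1 equiv), THF, −78 °C; then DMF; aq NH4Cl
Reagents that add atoms: N,N-dimethylformamide, CN(C)C=O
Why: Bromine–lithium exchange on the vinyl bromide followed by Bouveault-type formylation of the vinyllithium with DMF; the silyl ether sits on the adjacent sp3 carbon, so β-elimination is not possible in the five-membered ring.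

Step 4
Reactants: 4 (S)-5-[(tert-butyldimethylsilyl)oxy]-2-methylcyclopent-1-ene-1-carbaldehyde; 5 2-(trifluoromethyl)benzenesulfonohydrazide
Product: 6 N'-[(E)-{(5S)-5-[(tert-butyldimethylsilyl)oxy]-2-methylcyclopent-1-en-1-yl}methylidene]-2-(trifluoromethyl)benzenesulfonohydrazide
Conditions: MeOH, rt
Reagents that add atoms: 2-(trifluoromethyl)benzenesulfonohydrazide 5, NNS(=O)(=O)c1ccccc1C(F)(F)F
Why: Condensation of the enal with the sulfonyl hydrazide to the E-hydrazone; the electron-poor arylsulfonyl group allows Bamford–Stevens release of the diazo compound near room temperature in the next step.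

Step 5
Reactants: 6 N'-[(E)-{(5S)-5-[(tert-butyldimethylsilyl)oxy]-2-methylcyclopent-1-en-1-yl}methylidene]-2-(trifluoromethyl)benzenesulfonohydrazide; 7 isoprene
Product: 10 tert-butyl{[(3S,8aR)-6,8a-dimethyl-1,2,3,5,8,8a-hexahydroazulen-3-yl]oxy}dimethylsilane, via diazoalkene 8 (not isolated), via cis-divinylcyclopropane 9 (not isolated)
Conditions: NaH (2 equiv), Rh2(OAc)4 (2 mol %), isoprene (20 equiv), PhCF3, 40 °C, sealed tube; then toluene, 110 °C
Reagents that add atoms: isoprene 7, C=CC(C)=C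
Why: NaH converts 6 into its sodium salt, which loses sulfinate (Bamford–Stevens) to give diazoalkene 8; Rh2(OAc)4 decomposes 8 and transfers the electrophilic vinylcarbene to the more nucleophilic, methyl-bearing double bond of isoprene (bond C6–C7 plus a transient C6–C8 bond), and the cis-divinylcyclopropane 9 then undergoes a [3,3]-sigmatropic (Cope) rearrangement that forms C1–C10 and cleaves C6–C8. The closest known reaction type is the tandem cyclopropanation/Cope rearrangement of rhodium vinylcarbenes with 1,3-dienes, a formal (4+3) cycloaddition. The three-membered ring closes by (2+1) carbene transfer and the seven-membered ring by ring expansion through the boat transition state of the divinylcyclopropane rearrangement. The only stereocentre that survives, the quaternary C1, is controlled by the C4 silyloxy group: the carbene should react through the rotamer with rhodium turned away from the in-plane C1 methyl, the alkene approaches C6 anti to OTBS, and the boat Cope transfers this to C1 so that C10 bonds on the face opposite OTBS, leaving the methyl cis to the oxygen. The step needs site selectivity for the 1,1-disubstituted double bond of isoprene, which the developing tertiary allylic cation character should secure, and convergence of any trans-divinylcyclopropane, which at 110 °C should equilibrate by reversible C6–C8 homolysis and rearrange through the same OTBS-anti boat.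

Step 6
Reactants: 10 tert-butyl{[(3S,8aR)-6,8a-dimethyl-1,2,3,5,8,8a-hexahydroazulen-3-yl]oxy}dimethylsilane
Product: 11 tert-butyl{[(3S,6R,7S,8aR)-6,7-epoxy-6,8a-dimethyl-1,2,3,5,6,7,8,8a-octahydroazulen-3-yl]oxy}dimethylsilane (8α,9α-epoxide)
Conditions: mCPBA (1.05 equiv), NaHCO3, CH2Cl2, −20 → 0 °C
Reagents that add atoms: 3-chloroperoxybenzoic acid, OOC(=O)c1cccc(Cl)c1
Why: Prilezhaev epoxidation, expected at C8=C9 because C5=C6 is deactivated by the allylic silyloxy group and flanked by the quaternary C1, and expected from the α face because the C1 methyl lies gauche over the β face of C9.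

Step 7
Reactants: 11 tert-butyl{[(3S,6R,7S,8aR)-6,7-epoxy-6,8a-dimethyl-1,2,3,5,6,7,8,8a-octahydroazulen-3-yl]oxy}dimethylsilane
Product: 12 (3S,3aS,4S,6R,7S,8aR)-3-[(tert-butyldimethylsilyl)oxy]-6,7-epoxy-6,8a-dimethyldecahydroazulen-4-ol
Conditions: BH3·THF, THF, 0 °C → rt; then 3 M NaOH, 30% H2O2, 0 °C
Reagents that add atoms: hydrogen peroxide, OO
Why: Hydroboration–oxidation places boron on the less substituted C6 and hydrogen on C5 in a syn addition from the α face, opposite the C4 silyloxy group and the C1 methyl that flank C5, so 5α-H (trans ring fusion) and 6α-OH are set together; uncatalysed borane should leave the trisubstituted epoxide intact at this temperature.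

Step 8
Reactants: 12 (3S,3aS,4S,6R,7S,8aR)-3-[(tert-butyldimethylsilyl)oxy]-6,7-epoxy-6,8a-dimethyldecahydroazulen-4-ol; 13 4-(benzyloxy)benzoyl chloride
Product: 14 (3S,3aS,4S,6R,7S,8aR)-3-[(tert-butyldimethylsilyl)oxy]-6,7-epoxy-6,8a-dimethyldecahydroazulen-4-yl 4-(benzyloxy)benzoate
Conditions: Et3N, DMAP, CH2Cl2, rt → 40 °C
Reagents that add atoms: 4-(benzyloxy)benzoyl chloride 13, O=C(Cl)c1ccc(OCc2ccccc2)cc1
Why: DMAP-catalysed acylation of the only free hydroxyl, with retention at C6 because the C–O bond is not broken.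

Step 9
Reactants: 14 (3S,3aS,4S,6R,7S,8aR)-3-[(tert-butyldimethylsilyl)oxy]-6,7-epoxy-6,8a-dimethyldecahydroazulen-4-yl 4-(benzyloxy)benzoate
Product: 15 (3S,3aR,4S,6R,7S,8aR)-6,7-epoxy-3-hydroxy-6,8a-dimethyldecahydroazulen-4-yl 4-(benzyloxy)benzoate
Conditions: TBAF, AcOH, THF, rt
Reagents that add atoms: none
Why: Fluoride-mediated desilylation, buffered with acetic acid so that the benzoate should not migrate and the epoxide should not open.

Step 10
Reactants: 15 (3S,3aR,4S,6R,7S,8aR)-6,7-epoxy-3-hydroxy-6,8a-dimethyldecahydroazulen-4-yl 4-(benzyloxy)benzoate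
Product: 16 (3aS,4S,6R,7S,8aR)-6,7-epoxy-6,8a-dimethyl-3-oxodecahydroazulen-4-yl 4-(benzyloxy)benzoate
Conditions: Dess–Martin periodinane, NaHCO3, CH2Cl2, 0 °C → rt
Reagents that add atoms: none
Why: Dess–Martin oxidation under buffered, non-basic conditions, chosen so that the β-acyloxy ketone does not eliminate and the C5 stereocentre next to the new carbonyl is not epimerised.

Step 11
Reactants: 16 (3aS,4S,6R,7S,8aR)-6,7-epoxy-6,8a-dimethyl-3-oxodecahydroazulen-4-yl 4-(benzyloxy)benzoate
Product: 17 (3R,3aS,4S,6R,7S,8aR)-6,7-epoxy-3-hydroxy-6,8a-dimethyl-3-(propan-2-yl)decahydroazulen-4-yl 4-(benzyloxy)benzoate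
Conditions: i-PrMgCl, anhydrous CeCl3, THF, −78 °C; aq NH4Cl
Reagents that add atoms: isopropylmagnesium chloride, CC(C)[Mg]Cl
Why: Organocerium 1,2-addition, whose low basicity should suppress enolisation, β-elimination and attack on the ester or epoxide; the reagent should approach the cyclopentanone from the α face, anti to the C5–C6 bond and the 1,3-related C1 methyl, giving the 4β-hydroxyl with α-isopropyl.

Step 12
Reactants: 17 (3R,3aS,4S,6R,7S,8aR)-6,7-epoxy-3-hydroxy-6,8a-dimethyl-3-(propan-2-yl)decahydroazulen-4-yl 4-(benzyloxy)benzoate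
Product: 18 (3R,3aS,4S,6S,7S,8aR)-3,6,7-trihydroxy-6,8a-dimethyl-3-(propan-2-yl)decahydroazulen-4-yl 4-(benzyloxy)benzoate
Conditions: cat. HClO4, THF/H2O, 0 °C
Reagents that add atoms: water, O
Why: Acid-catalysed epoxide hydrolysis, in which water opens the protonated epoxide at the tertiary C8 with inversion from the β face and leaves the C9–O bond untouched, so the 8α,9α-epoxide should give the trans 8β,9α-diol; the 6α-benzoate cannot reach the β face, and low temperature is meant to keep the 4β-hydroxyl from transannular attack.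

Step 13
Reactants: 18 (3R,3aS,4S,6S,7S,8aR)-3,6,7-trihydroxy-6,8a-dimethyl-3-(propan-2-yl)decahydroazulen-4-yl 4-(benzyloxy)benzoate
Product: 19 (3R,3aS,4S,6S,7S,8aR)-3,6,7-trihydroxy-6,8a-dimethyl-3-(propan-2-yl)decahydroazulen-4-yl 4-hydroxybenzoate (CNP0197754.1)
Conditions: H2 (1 atm), 10% Pd/C, EtOAc, rt
Reagents that add atoms: none
Why: Hydrogenolysis of the benzyl aryl ether; no alkene or epoxide remains, and the ester and alcohols are inert.

Compound list
1 | 2-bromo-3-methylcyclopent-2-en-1-one | CC1=C(Br)C(=O)CC1 | starting material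
2 | (S)-2-bromo-3-methylcyclopent-2-en-1-ol | O[C@H]1CCC(C)=C1Br | intermediate
3 | (S)-[(2-bromo-3-methylcyclopent-2-en-1-yl)oxy](tert-butyl)dimethylsilane | CC(C)(C)[Si](C)(C)O[C@H]1CCC(C)=C1Br | intermediate
4 | (S)-5-[(tert-butyldimethylsilyl)oxy]-2-methylcyclopent-1-ene-1-carbaldehyde | CC(C)(C)[Si](C)(C)O[C@H]1CCC(C)=C1C=O | intermediate
5 | 2-(trifluoromethyl)benzenesulfonohydrazide | NNS(=O)(=O)c1ccccc1C(F)(F)F | starting material
6 | N'-[(E)-{(5S)-5-[(tert-butyldimethylsilyl)oxy]-2-methylcyclopent-1-en-1-yl}methylidene]-2-(trifluoromethyl)benzenesulfonohydrazide | CC(C)(C)[Si](C)(C)O[C@H]1CCC(C)=C1/C=N/NS(=O)(=O)c1ccccc1C(F)(F)F | intermediate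
7 | isoprene (2-methylbuta-1,3-diene) | C=CC(C)=C | starting material
8 | tert-butyl{[(1S)-2-(diazomethyl)-3-methylcyclopent-2-en-1-yl]oxy}dimethylsilane | CC(C)(C)[Si](C)(C)O[C@H]1CCC(C)=C1C=[N+]=[N-] | intermediate (not isolated)
9 | tert-butyl({(1S)-2-[(1R,2R)-2-ethenyl-2-methylcyclopropyl]-3-methylcyclopent-2-en-1-yl}oxy)dimethylsilane | CC(C)(C)[Si](C)(C)O[C@H]1CCC(C)=C1[C@@H]1C[C@]1(C)C=C | intermediate (not isolated)
10 | tert-butyl{[(3S,8aR)-6,8a-dimethyl-1,2,3,5,8,8a-hexahydroazulen-3-yl]oxy}dimethylsilane | CC(C)(C)[Si](C)(C)O[C@H]1CC[C@]2(C)CC=C(C)CC=C12 | intermediate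
11 | tert-butyl{[(3S,6R,7S,8aR)-6,7-epoxy-6,8a-dimethyl-1,2,3,5,6,7,8,8a-octahydroazulen-3-yl]oxy}dimethylsilane | CC(C)(C)[Si](C)(C)O[C@H]1CC[C@]2(C)C[C@@H]3O[C@]3(C)CC=C12 | intermediate
12 | (3S,3aS,4S,6R,7S,8aR)-3-[(tert-butyldimethylsilyl)oxy]-6,7-epoxy-6,8a-dimethyldecahydroazulen-4-ol | CC(C)(C)[Si](C)(C)O[C@H]1CC[C@]2(C)C[C@@H]3O[C@]3(C)C[C@H](O)[C@H]21 | intermediate
13 | 4-(benzyloxy)benzoyl chloride | O=C(Cl)c1ccc(OCc2ccccc2)cc1 | starting material
14 | (3S,3aS,4S,6R,7S,8aR)-3-[(tert-butyldimethylsilyl)oxy]-6,7-epoxy-6,8a-dimethyldecahydroazulen-4-yl 4-(benzyloxy)benzoate | CC(C)(C)[Si](C)(C)O[C@H]1CC[C@]2(C)C[C@@H]3O[C@]3(C)C[C@H](OC(=O)c3ccc(OCc4ccccc4)cc3)[C@H]21 | intermediate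
15 | (3S,3aR,4S,6R,7S,8aR)-6,7-epoxy-3-hydroxy-6,8a-dimethyldecahydroazulen-4-yl 4-(benzyloxy)benzoate | O[C@H]1CC[C@]2(C)C[C@@H]3O[C@]3(C)C[C@H](OC(=O)c3ccc(OCc4ccccc4)cc3)[C@H]21 | intermediate
16 | (3aS,4S,6R,7S,8aR)-6,7-epoxy-6,8a-dimethyl-3-oxodecahydroazulen-4-yl 4-(benzyloxy)benzoate | O=C1CC[C@]2(C)C[C@@H]3O[C@]3(C)C[C@H](OC(=O)c3ccc(OCc4ccccc4)cc3)[C@H]21 | intermediate
17 | (3R,3aS,4S,6R,7S,8aR)-6,7-epoxy-3-hydroxy-6,8a-dimethyl-3-(propan-2-yl)decahydroazulen-4-yl 4-(benzyloxy)benzoate | CC(C)[C@]1(O)CC[C@]2(C)C[C@@H]3O[C@]3(C)C[C@H](OC(=O)c3ccc(OCc4ccccc4)cc3)[C@H]21 | intermediate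
18 | (3R,3aS,4S,6S,7S,8aR)-3,6,7-trihydroxy-6,8a-dimethyl-3-(propan-2-yl)decahydroazulen-4-yl 4-(benzyloxy)benzoate | CC(C)[C@]1(O)CC[C@]2(C)C[C@H](O)[C@@](C)(O)C[C@H](OC(=O)c3ccc(OCc4ccccc4)cc3)[C@H]21 | intermediate
19 | (3R,3aS,4S,6S,7S,8aR)-3,6,7-trihydroxy-6,8a-dimethyl-3-(propan-2-yl)decahydroazulen-4-yl 4-hydroxybenzoate | CC(C)[C@]1(O)CC[C@]2(C)C[C@H](O)[C@@](C)(O)C[C@H](OC(=O)c3ccc(O)cc3)[C@H]21 | target

Total step count: 13. Longest linear sequence: 13 steps (1 → 19).

Steps most likely to fail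

Step 5 (key step). The carbene may attack the unsubstituted vinyl group of isoprene as well, which would place the ring methyl on C9. In addition, diazoalkene 8 may close to a 3H-pyrazole or the carbene may collapse by 1,4-hydrogen shift before it is trapped. The fallback sets out from hydrazone 6 and changes the diene to one in which only the isopropenyl double bond is nucleophilic. This is 3-methylbuta-1,3-dien-2-yl trifluoromethanesulfonate F1, made from 3-methylbut-3-en-2-one with KHMDS and PhNTf2. Under the conditions of step 5 the cascade should pass through the triflyloxy divinylcyclopropane F2 to the vinyl triflate (3S,8aR)-3-[(tert-butyldimethylsilyl)oxy]-6,8a-dimethyl-1,2,3,5,8,8a-hexahydroazulen-7-yl trifluoromethanesulfonate F3. The tetrasubstituted, electron-poor enol triflate should not be hydroborated, so BH3·THF then NaOH/H2O2 should act on C5=C6 alone and give the alcohol F4. Palladium-catalysed formate reduction (Pd(OAc)2, PPh3, Et3N, HCO2H, DMF, 60 °C) should then give the homoallylic alcohol F5. Vanadium-catalysed epoxidation (VO(acac)2, t-BuOOH), directed by the 6α-hydroxyl to the α face of C8=C9, returns to the route at 12.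

Step 6. The peracid may attack C8=C9 partly from the β face, or attack C5=C6, so that facial and site selectivity are eroded. The fallback sets out from 10 and uses the epoxide only as a temporary mask for C8=C9. The mixture of 11 and its 8β,9β-epoxide isomer F6 is carried through the hydroboration of step 7 to 12 and the epimeric epoxy alcohol F7. Both are deoxygenated with lower-valent tungsten (WCl6, n-BuLi, THF) to the single homoallylic alcohol F5. Hydroxyl-directed epoxidation (VO(acac)2, t-BuOOH) then fixes the α face and returns to the route at 12.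

Step 11. The ketone may enolise towards C5 and expel the benzoate, or be reduced by β-hydride transfer from the secondary alkyl reagent instead of adding it. The fallback sets out from 16 and uses an sp2 nucleophile that has no transferable β-hydrogen and is smaller and less basic. Isopropenylmagnesium bromide with CeCl3 should give the isopropenyl carbinol (3S,3aS,4S,6R,7S,8aR)-6,7-epoxy-3-hydroxy-6,8a-dimethyl-3-(prop-1-en-2-yl)decahydroazulen-4-yl 4-(benzyloxy)benzoate F8. Hydrogenation over Pd/C should saturate the isopropenyl group and remove the benzyl ether in one operation, giving the epoxy phenol F9. Acid hydrolysis as in step 12 then gives the target 19 directly.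

Further compounds
F1 | step 5 | 3-methylbuta-1,3-dien-2-yl trifluoromethanesulfonate | C=C(C)C(=C)OS(=O)(=O)C(F)(F)F
F2 | step 5 | 1-[(1S,2S)-2-{(5S)-5-[(tert-butyldimethylsilyl)oxy]-2-methylcyclopent-1-en-1-yl}-1-methylcyclopropyl]ethenyl trifluoromethanesulfonate | CC(C)(C)[Si](C)(C)O[C@H]1CCC(C)=C1[C@@H]1C[C@]1(C)C(=C)OS(=O)(=O)C(F)(F)F
F3 | step 5 | (3S,8aR)-3-[(tert-butyldimethylsilyl)oxy]-6,8a-dimethyl-1,2,3,5,8,8a-hexahydroazulen-7-yl trifluoromethanesulfonate | CC(C)(C)[Si](C)(C)O[C@H]1CC[C@]2(C)CC(OS(=O)(=O)C(F)(F)F)=C(C)CC=C12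
F4 | step 5 | (3S,3aS,4S,8aR)-3-[(tert-butyldimethylsilyl)oxy]-4-hydroxy-6,8a-dimethyl-1,2,3,3a,4,5,8,8a-octahydroazulen-7-yl trifluoromethanesulfonate | CC(C)(C)[Si](C)(C)O[C@H]1CC[C@]2(C)CC(OS(=O)(=O)C(F)(F)F)=C(C)C[C@H](O)[C@H]21
F5 | step 5 | (3S,3aS,4S,8aR)-3-[(tert-butyldimethylsilyl)oxy]-6,8a-dimethyl-1,2,3,3a,4,5,8,8a-octahydroazulen-4-ol | CC(C)(C)[Si](C)(C)O[C@H]1CC[C@]2(C)CC=C(C)C[C@H](O)[C@H]21
F6 | step 6 | tert-butyl{[(3S,6S,7R,8aR)-6,7-epoxy-6,8a-dimethyl-1,2,3,5,6,7,8,8a-octahydroazulen-3-yl]oxy}dimethylsilane | CC(C)(C)[Si](C)(C)O[C@H]1CC[C@]2(C)C[C@H]3O[C@@]3(C)CC=C12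
F7 | step 6 | (3S,3aS,4S,6S,7R,8aR)-3-[(tert-butyldimethylsilyl)oxy]-6,7-epoxy-6,8a-dimethyldecahydroazulen-4-ol | CC(C)(C)[Si](C)(C)O[C@H]1CC[C@]2(C)C[C@H]3O[C@@]3(C)C[C@H](O)[C@H]21
F8 | step 11 | (3S,3aS,4S,6R,7S,8aR)-6,7-epoxy-3-hydroxy-6,8a-dimethyl-3-(prop-1-en-2-yl)decahydroazulen-4-yl 4-(benzyloxy)benzoate | C=C(C)[C@]1(O)CC[C@]2(C)C[C@@H]3O[C@]3(C)C[C@H](OC(=O)c3ccc(OCc4ccccc4)cc3)[C@H]21
F9 | step 11 | (3R,3aS,4S,6R,7S,8aR)-6,7-epoxy-3-hydroxy-6,8a-dimethyl-3-(propan-2-yl)decahydroazulen-4-yl 4-hydroxybenzoate | CC(C)[C@]1(O)CC[C@]2(C)C[C@@H]3O[C@]3(C)C[C@H](OC(=O)c3ccc(O)cc3)[C@H]21
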